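**Retrosynthetic overview**

- The sulfate goes on late. The 7-OH of a 5,7-diol is sulfated while O3 and O4′ carry benzyl groups and the 5-OH is held in a hydrogen bond to the C4 carbonyl; hydrogenolysis then frees O3 and O4′.
- The C3 hydroxyl is made from the C2=C3 bond of a flavone by epoxidation and isomerisation, so the 3-unsubstituted flavone is the pivot.
- Feature used: in ring C the carbonyl carbon C4 sits between C4a of ring A and C3, and the C3–C2 unit carries ring B and ends at O1. C4 can therefore enter as carbon monoxide between an ortho-iodophenol (C4a–I, O1–H) and an arylacetylene (C3≡C2–ring B), forming C4a–C4, C4–C3 and O1–C2 in one palladium-catalysed operation.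
- Ring order: rings A and B are bought (phloroglucinol, O-benzylvanillin); ring C is the only ring built, in the carbonylative annulation.

Key step: step 4

Assumption: the sulfate monoesters 14 and 15 are drawn as free hydrogen sulfates, as the target is. At the bench 14 would be converted on work-up into its sodium salt, because pyridinium ions slow benzyl ether hydrogenolysis on Pd/C and the free acid hydrolyses itself. The acid form of 15 would be released only at the end by a cold pass through an H+ exchange resin.

**Route**

Step 1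
Reactants: 1 phloroglucinol (benzene-1,3,5-triol)
Product: 2 3,5-bis(methoxymethoxy)phenol
Conditions: MOMCl (2.0 equiv), i-Pr2NEt (2.2 equiv), DMF, 0 °C to rt; chromatography
Reagents that add atoms: chloromethyl methyl ether, COCCl
Why: O-alkylation of the phenol with the hard oxocarbenium-type electrophile (Williamson-type MOM protection) is statistical among three equivalent hydroxyls, so two equivalents should give the bis-ether as the main fraction, with the mono- and tris-ethers separable and recyclable.

Step 2
Reactants: 2 3,5-bis(methoxymethoxy)phenol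
Product: 3 2-iodo-3,5-bis(methoxymethoxy)phenol
Conditions: N-iodosuccinimide (1.0 equiv), CH2Cl2, −20 °C to 0 °C
Reagents that add atoms: N-iodosuccinimide, O=C1CCC(=O)N1I
Why: Electrophilic aromatic iodination under acid-free conditions that spare the MOM acetals; the two equivalent positions ortho to the free hydroxyl lie between OH and one OMOM, whereas the single para position is buried between two OMOM groups, so the ortho iodide should predominate and the symmetric para isomer is removed by chromatography.

Step 3
Reactants: 4 4-(benzyloxy)-3-methoxybenzaldehyde (O-benzylvanillin)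
Product: 5 1-(benzyloxy)-4-ethynyl-2-methoxybenzene
Conditions: dimethyl (1-diazo-2-oxopropyl)phosphonate (1.3 equiv), K2CO3 (2 equiv), MeOH/THF, rt
Reagents that add atoms: dimethyl (1-diazo-2-oxopropyl)phosphonate, COP(=O)(OC)C(=[N+]=[N-])C(C)=O
Why: Ohira–Bestmann (Seyferth–Gilbert) homologation: methanolysis of the acetyl group gives the diazomethylphosphonate anion, which adds to the non-enolisable aldehyde, and loss of dimethyl phosphate and N2 with a 1,2-hydride shift gives the terminal alkyne, the benzyl ether being inert to K2CO3/MeOH.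

Step 4
Reactants: 3 2-iodo-3,5-bis(methoxymethoxy)phenol; 5 1-(benzyloxy)-4-ethynyl-2-methoxybenzene (1.3 equiv); 6 carbon monoxide
Product: 9 2-[4-(benzyloxy)-3-methoxyphenyl]-5,7-bis(methoxymethoxy)-4H-chromen-4-one, via ortho-hydroxyaryl ynone 7 (not isolated), via diethylamino enone 8 (not isolated)
Conditions: PdCl2(PPh3)2 (5 mol %), CO (20 bar), Et2NH (solvent), 120 °C, autoclave, no copper salt
Reagents that add atoms: none
Why: PdCl2(PPh3)2 is reduced in the amine to zerovalent palladium, which inserts into the C–I bond of 3; CO then inserts to give the aroylpalladium iodide, and amine-assisted transfer of the acetylide of 5 followed by reductive elimination forms C4a–C4 and C4–C3 in ynone 7. Diethylamine adds to the ynone β-carbon to give enaminone 8, and the ortho phenol oxygen O1 attacks that same carbon (the future C2) and expels the amine, so ring C closes by a 6-endo addition–elimination that forms O1–C2. The closest known reaction type is the palladium-catalysed carbonylative annulation of ortho-iodophenols with terminal arylalkynes to flavones in a secondary amine. No stereocenter is formed. The step needs carbonylation ahead of direct alkynylation, and six-membered (flavone) ahead of five-membered 5-exo (aurone) closure: copper-free conditions, CO pressure and the crowded, electron-rich arylpalladium flanked by OH and OMOM favour CO insertion, and in enaminone 8 only the amine-bearing carbon is electrophilic, which leaves the 6-endo path alone open. The MOM and benzyl ethers are inert to the hot basic medium.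

Step 5
Reactants: 9 2-[4-(benzyloxy)-3-methoxyphenyl]-5,7-bis(methoxymethoxy)-4H-chromen-4-one
Product: 11 2-[4-(benzyloxy)-3-methoxyphenyl]-3-hydroxy-5,7-bis(methoxymethoxy)-4H-chromen-4-one, via flavone epoxide 10 (not isolated)
Conditions: dimethyldioxirane (acetone solution, 3–4 equiv), CH2Cl2, 0 °C to rt; then p-TsOH·H2O (cat.), CH2Cl2, rt, short
Reagents that add atoms: dimethyldioxirane, CC1(C)OO1
Why: Dioxirane epoxidation of the C2=C3 bond of the flavone, then acid-catalysed opening of the epoxide at C2 (cation stabilised by O1 and the para-benzyloxyaryl ring) and loss of H3 gives the flavonol, a known flavone-to-flavonol sequence in which brief catalytic acid in an aprotic solvent should spare the MOM ethers.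

Step 6
Reactants: 11 2-[4-(benzyloxy)-3-methoxyphenyl]-3-hydroxy-5,7-bis(methoxymethoxy)-4H-chromen-4-one
Product: 12 3-(benzyloxy)-2-[4-(benzyloxy)-3-methoxyphenyl]-5,7-bis(methoxymethoxy)-4H-chromen-4-one
Conditions: BnBr (1.2 equiv), K2CO3, DMF, rt to 40 °C
Reagents that add atoms: benzyl bromide, BrCc1ccccc1
Why: Williamson etherification of the only free hydroxyl, whose enolic acidity lets K2CO3 deprotonate it, while the MOM and benzyl ethers are inert.

Step 7
Reactants: 12 3-(benzyloxy)-2-[4-(benzyloxy)-3-methoxyphenyl]-5,7-bis(methoxymethoxy)-4H-chromen-4-one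
Product: 13 3-(benzyloxy)-2-[4-(benzyloxy)-3-methoxyphenyl]-5,7-dihydroxy-4H-chromen-4-one
Conditions: HCl (methanolic, ca. 1 M), MeOH/THF, 40–50 °C
Reagents that add atoms: none
Why: Acid-catalysed transacetalisation (methanolysis of the MOM acetals) releases both ring A phenols, while the benzyl ethers, the aryl methyl ether and the chromone are stable to dilute methanolic HCl.

Step 8
Reactants: 13 3-(benzyloxy)-2-[4-(benzyloxy)-3-methoxyphenyl]-5,7-dihydroxy-4H-chromen-4-one
Product: 14 3-(benzyloxy)-2-[4-(benzyloxy)-3-methoxyphenyl]-5-hydroxy-4-oxo-4H-chromen-7-yl hydrogen sulfate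
Conditions: SO3·pyridine (3 equiv), pyridine, rt
Reagents that add atoms: sulfur trioxide–pyridine complex, O=S(=O)([O-])[n+]1ccccc1
Why: O-Sulfonation of a phenol with the SO3·pyridine complex: the 5-OH is locked in a hydrogen bond to the C4 carbonyl and is the least nucleophilic hydroxyl of a flavonoid, so the acidic, unhindered 7-OH should react alone, O3 and O4′ being blocked as benzyl ethers.

Step 9
Reactants: 14 3-(benzyloxy)-2-[4-(benzyloxy)-3-methoxyphenyl]-5-hydroxy-4-oxo-4H-chromen-7-yl hydrogen sulfate
Product: 15 3,5-dihydroxy-2-(4-hydroxy-3-methoxyphenyl)-4-oxo-4H-chromen-7-yl hydrogen sulfate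
Conditions: H2 (1 bar), 10% Pd/C, MeOH/THF, rt
Reagents that add atoms: none
Why: Catalytic hydrogenolysis cleaves both benzyl ethers, while the aryl sulfate monoester (handled as its salt), the aryl methyl ether and the tetrasubstituted C2=C3 bond are not reduced by H2 over Pd/C at room temperature.

**Compound list**

1 | phloroglucinol (benzene-1,3,5-triol) | Oc1cc(O)cc(O)c1 | starting material
2 | 3,5-bis(methoxymethoxy)phenol | COCOc1cc(O)cc(OCOC)c1 | intermediate
3 | 2-iodo-3,5-bis(methoxymethoxy)phenol | COCOc1cc(O)c(I)c(OCOC)c1 | intermediate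
4 | 4-(benzyloxy)-3-methoxybenzaldehyde | COc1cc(C=O)ccc1OCc1ccccc1 | starting material
5 | 1-(benzyloxy)-4-ethynyl-2-methoxybenzene | C#Cc1ccc(OCc2ccccc2)c(OC)c1 | intermediate
6 | carbon monoxide | [C-]#[O+] | starting material
7 | 3-[4-(benzyloxy)-3-methoxyphenyl]-1-[2-hydroxy-4,6-bis(methoxymethoxy)phenyl]prop-2-yn-1-one (not isolated) | COCOc1cc(O)c(C(=O)C#Cc2ccc(OCc3ccccc3)c(OC)c2)c(OCOC)c1 | intermediate
8 | (E)-3-[4-(benzyloxy)-3-methoxyphenyl]-3-(diethylamino)-1-[2-hydroxy-4,6-bis(methoxymethoxy)phenyl]prop-2-en-1-one (not isolated) | CCN(CC)/C(=C/C(=O)c1c(O)cc(OCOC)cc1OCOC)c1ccc(OCc2ccccc2)c(OC)c1 | intermediate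
9 | 2-[4-(benzyloxy)-3-methoxyphenyl]-5,7-bis(methoxymethoxy)-4H-chromen-4-one | COCOc1cc(OCOC)c2c(c1)oc(-c1ccc(OCc3ccccc3)c(OC)c1)cc2=O | intermediate
10 | racemic 2-[4-(benzyloxy)-3-methoxyphenyl]-2,3-epoxy-5,7-bis(methoxymethoxy)chroman-4-one (flavone 2,3-epoxide, oxirane cis-fused across C2–C3; one enantiomer drawn; not isolated) | O=C1c2c(OCOC)cc(OCOC)cc2O[C@@]2(c3ccc(OCc4ccccc4)c(OC)c3)O[C@@H]12 | intermediate
11 | 2-[4-(benzyloxy)-3-methoxyphenyl]-3-hydroxy-5,7-bis(methoxymethoxy)-4H-chromen-4-one | COCOc1cc(OCOC)c2c(c1)oc(-c1ccc(OCc3ccccc3)c(OC)c1)c(O)c2=O | intermediate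
12 | 3-(benzyloxy)-2-[4-(benzyloxy)-3-methoxyphenyl]-5,7-bis(methoxymethoxy)-4H-chromen-4-one | COCOc1cc(OCOC)c2c(c1)oc(-c1ccc(OCc3ccccc3)c(OC)c1)c(OCc1ccccc1)c2=O | intermediate
13 | 3-(benzyloxy)-2-[4-(benzyloxy)-3-methoxyphenyl]-5,7-dihydroxy-4H-chromen-4-one | COc1cc(-c2oc3cc(O)cc(O)c3c(=O)c2OCc2ccccc2)ccc1OCc1ccccc1 | intermediate
14 | 3-(benzyloxy)-2-[4-(benzyloxy)-3-methoxyphenyl]-5-hydroxy-4-oxo-4H-chromen-7-yl hydrogen sulfate | COc1cc(-c2oc3cc(OS(=O)(=O)O)cc(O)c3c(=O)c2OCc2ccccc2)ccc1OCc1ccccc1 | intermediate
15 | 3,5-dihydroxy-2-(4-hydroxy-3-methoxyphenyl)-4-oxo-4H-chromen-7-yl hydrogen sulfate | COc1cc(-c2oc3cc(OS(=O)(=O)O)cc(O)c3c(=O)c2O)ccc1O | target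

**Step count and risks**

Total step count: 9. Longest linear sequence: 8 steps (steps 1, 2, 4, 5, 6, 7, 8, 9, from phloroglucinol).

Steps most likely to fail:

1. Step 4 (key step). The arylpalladium may couple with the alkyne before CO inserts and then close to a 2-arylbenzofuran. The aroylpalladium may be captured by diethylamine to give the amide. The ynone may close 5-exo to the aurone, or the iodide may be lost reductively. Fallback (sets out from phenol 2 and alkyne 5, returns at flavone 9): the carbonyl carbon is installed first as an aldehyde. Magnesium-phenoxide-directed ortho-formylation of 2 (MgCl2, Et3N, paraformaldehyde, MeCN, reflux; Casnati–Skattebøl conditions, ortho to the free OH only) should give 2-hydroxy-4,6-bis(methoxymethoxy)benzaldehyde F1. Alkyne 5, deprotonated with n-BuLi (2.2 equiv, THF, −78 °C to 0 °C), adds to F1 to give racemic 3-[4-(benzyloxy)-3-methoxyphenyl]-1-[2-hydroxy-4,6-bis(methoxymethoxy)phenyl]prop-2-yn-1-ol F2. F2 is oxidised crude with MnO2 in CH2Cl2 to ynone 7. Et2NH in EtOH (rt to reflux) then takes 7 through enaminone 8 to flavone 9 by the same 6-endo addition–elimination.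

2. Step 2. Iodination may go para to the free hydroxyl (between the two MOM ethers) in competition with the ortho position, or run on to the diiodide. Fallback (sets out from 2, returns at 3): directed ortho-metalation replaces electrophilic substitution. Carbamoylation of 2 (ClCONEt2, K2CO3, MeCN, reflux) gives 3,5-bis(methoxymethoxy)phenyl diethylcarbamate F3. s-BuLi/TMEDA (THF, −78 °C) should deprotonate between the carbamate, the strongest directing group present, and the neighbouring OMOM; an I2 quench gives 2-iodo-3,5-bis(methoxymethoxy)phenyl diethylcarbamate F4. Hydrolysis of the carbamate (NaOH, EtOH/H2O, reflux) returns iodophenol 3.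

3. Step 5. Epoxidation of the electron-poor chromone double bond may be slow, the C5 MOM ether may be cleaved during the acid isomerisation, or the electron-rich rings may be over-oxidised. Fallback (sets out from 9, returns at 11): C3 is hydroxylated through the anion. Deprotonation of 9 at C3 with LiN(i-Pr)2 (THF, −78 °C) and trapping with B(OMe)3 should give dimethyl {2-[4-(benzyloxy)-3-methoxyphenyl]-5,7-bis(methoxymethoxy)-4-oxo-4H-chromen-3-yl}boronate F5. Oxidation in the same flask with H2O2/AcOH (0 °C) gives flavonol 11 with no acid-labile epoxide on the way.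

Further compounds
F1 | step 4 | 2-hydroxy-4,6-bis(methoxymethoxy)benzaldehyde | COCOc1cc(O)c(C=O)c(OCOC)c1
F2 | step 4 | racemic 3-[4-(benzyloxy)-3-methoxyphenyl]-1-[2-hydroxy-4,6-bis(methoxymethoxy)phenyl]prop-2-yn-1-ol | COCOc1cc(O)c(C(O)C#Cc2ccc(OCc3ccccc3)c(OC)c2)c(OCOC)c1
F3 | step 2 | 3,5-bis(methoxymethoxy)phenyl diethylcarbamate | CCN(CC)C(=O)Oc1cc(OCOC)cc(OCOC)c1
F4 | step 2 | 2-iodo-3,5-bis(methoxymethoxy)phenyl diethylcarbamate | CCN(CC)C(=O)Oc1cc(OCOC)cc(OCOC)c1I
F5 | step 5 | dimethyl {2-[4-(benzyloxy)-3-methoxyphenyl]-5,7-bis(methoxymethoxy)-4-oxo-4H-chromen-3-yl}boronate | COB(OC)c1c(-c2ccc(OCc3ccccc3)c(OC)c2)oc2cc(OCOC)cc(OCOC)c2c1=O
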